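**Plan**
Retrosynthesis (flavan numbering): the aryl ester bond C(=O)–O3' is cut first, then C4–C4a of ring C, then the ether bond O1–C2, and last the C2=C3 alkene of a cinnamyl side chain. This leads back to methyl gallate, 3,5-bis(benzyloxy)phenol, a two-carbon ylide and tribenzylgallic acid.
Enabling feature: C4 is a bare CH2 between the oxygen-bearing C3 and C4a, and C4a is a ring A carbon ortho to O1, ortho to O5 and para to O7. A C3–C4 oxirane on a 3,5-dialkoxyphenyl ether therefore presents an unhindered electrophilic carbon to the most electron-rich arene position at six-ring distance.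
Forward: ring B is differentiated (benzyl on O4'/O5', allyl on O3'), extended to the E-cinnamyl alcohol and epoxidised. Ring A is joined through O1 by opening that epoxide at C2, the diol is re-closed to the C3–C4 oxirane, and ring C is closed. O3 is then capped, O3' freed and galloylated, and hydrogenolysis ends the route.
Stereochemistry: one Katsuki–Sharpless epoxidation with L-(+)-DIPT sets both centres (2S,3S in the epoxy alcohol). The C3–O bond is never broken afterwards (3S), and the phenoxide inverts the benzylic centre once (to 2R), which gives the trans 2R,3S array.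

Key step: step 9

Remark: flavan numbering (O1, C2, C3, C4, C4a, C8a, primed numbers for ring B) is also used for the open-chain intermediates, and 1, 5, 10 and 17 are taken to be catalogue chemicals.

Step 1
Reactants: 1 methyl gallate
Product: 2 methyl 3,4-bis(benzyloxy)-5-hydroxybenzoate
Conditions: BnBr (2.0 equiv), K2CO3 (2.1 equiv), DMF, rt; chromatography
Reagents that add atoms: benzyl bromide, BrCc1ccccc1
Why: Williamson etherification under stoichiometric control: O4–H, para to the ester, is the most acidic hydroxyl and reacts first, the second benzyl group then goes to one of the two equivalent neighbours, and under- and over-benzylated material is removed by chromatography.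

Step 2
Reactants: 2 methyl 3,4-bis(benzyloxy)-5-hydroxybenzoate
Product: 3 methyl 3-(allyloxy)-4,5-bis(benzyloxy)benzoate
Conditions: allyl bromide, K2CO3, DMF, 40 °C
Reagents that add atoms: allyl bromide, C=CCBr
Why: Williamson allylation of the single remaining phenol tags the future O3' with a group that zerovalent palladium can later remove while benzyl ethers stay.

Step 3
Reactants: 3 methyl 3-(allyloxy)-4,5-bis(benzyloxy)benzoate
Product: 4 [3-(allyloxy)-4,5-bis(benzyloxy)phenyl]methanol
Conditions: LiAlH4, THF, 0 °C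
Reagents that add atoms: none
Why: Hydride reduction of an aryl ester to the benzylic alcohol, to which aryl benzyl and aryl allyl ethers are inert.

Step 4
Reactants: 4 [3-(allyloxy)-4,5-bis(benzyloxy)phenyl]methanol; 5 ethyl (triphenylphosphoranylidene)acetate
Product: 7 ethyl (E)-3-[3-(allyloxy)-4,5-bis(benzyloxy)phenyl]prop-2-enoate, via aldehyde 6 (not isolated)
Conditions: MnO2 (10 equiv), 5 (1.2 equiv), CH2Cl2, rt
Reagents that add atoms: none
Why: Tandem oxidation–Wittig olefination: MnO2 oxidises only the benzylic alcohol, the stabilised ylide intercepts aldehyde 6 as it forms, and stabilised ylides give the E-enoate.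

Step 5
Reactants: 7 ethyl (E)-3-[3-(allyloxy)-4,5-bis(benzyloxy)phenyl]prop-2-enoate
Product: 8 (E)-3-[3-(allyloxy)-4,5-bis(benzyloxy)phenyl]prop-2-en-1-ol
Conditions: i-Bu2AlH (2.3 equiv), CH2Cl2, −78 °C
Reagents that add atoms: none
Why: 1,2-Reduction of an enoate with i-Bu2AlH at low temperature delivers the allylic alcohol and leaves both alkenes in place.

Step 6
Reactants: 8 (E)-3-[3-(allyloxy)-4,5-bis(benzyloxy)phenyl]prop-2-en-1-ol
Product: 9 {(2S,3S)-3-[3-(allyloxy)-4,5-bis(benzyloxy)phenyl]oxiran-2-yl}methanol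
Conditions: Ti(OiPr)4 (10 mol%), L-(+)-DIPT (12 mol%), TBHP (2 equiv, decane), 4 Å MS, CH2Cl2, −20 °C; basic work-up, Et3N-deactivated silica
Reagents that add atoms: tert-butyl hydroperoxide, CC(C)(C)OO
Why: Katsuki–Sharpless asymmetric epoxidation: the allylic hydroxyl binds to the catalyst formed from Ti(OiPr)4 and L-(+)-DIPT, which converts E-cinnamyl-type alcohols into the (2S,3S)-epoxy alcohols and so sets both stereocentres at once, whereas the allyl ether alkene has no hydroxyl to direct the oxidant and is left alone.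

Step 7
Reactants: 9 {(2S,3S)-3-[3-(allyloxy)-4,5-bis(benzyloxy)phenyl]oxiran-2-yl}methanol; 10 3,5-bis(benzyloxy)phenol
Product: 11 (2S,3R)-3-[3-(allyloxy)-4,5-bis(benzyloxy)phenyl]-3-[3,5-bis(benzyloxy)phenoxy]propane-1,2-diol
Conditions: 10 (1.5 equiv), Cs2CO3 (0.3 equiv), DMF, 70 °C
Reagents that add atoms: none
Why: Base-mediated phenolysis of a 3-aryl-2,3-epoxy alcohol, an SN2 addition that keeps all atoms of both partners: the phenoxide attacks from the rear at the benzylic oxirane carbon, which the aryl group activates while the CH2OH group deactivates its neighbour, so this centre is inverted (S to R, the future C2), the other keeps its C–O bond (S, the future C3), and a deficit of base relative to phenol keeps the alkoxide level low and holds back Payne rearrangement.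

Step 8
Reactants: 11 (2S,3R)-3-[3-(allyloxy)-4,5-bis(benzyloxy)phenyl]-3-[3,5-bis(benzyloxy)phenoxy]propane-1,2-diol
Product: 13 (2S)-2-{(R)-[3-(allyloxy)-4,5-bis(benzyloxy)phenyl][3,5-bis(benzyloxy)phenoxy]methyl}oxirane, via primary tosylate 12 (not isolated)
Conditions: TsCl (1.05 equiv), Et3N, Bu2SnO (2 mol%), CH2Cl2, 0 °C to rt; then K2CO3, MeOH, rt
Reagents that add atoms: 4-toluenesulfonyl chloride, Cc1ccc(cc1)S(=O)(=O)Cl (its atoms stay in 12 only and are lost again in 13)
Why: Tin-catalysed monotosylation picks the primary hydroxyl through the dibutylstannylene acetal, and the secondary alkoxide then expels the tosylate in a 3-exo-tet Williamson closure in which the C3–O bond, and hence the S configuration, is retained.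

Step 9
Reactants: 13 (2S)-2-{(R)-[3-(allyloxy)-4,5-bis(benzyloxy)phenyl][3,5-bis(benzyloxy)phenoxy]methyl}oxirane
Product: 14 (2R,3S)-2-[3-(allyloxy)-4,5-bis(benzyloxy)phenyl]-5,7-bis(benzyloxy)chroman-3-ol
Conditions: AuCl3 (5 mol%), AgOTf (15 mol%), 4 Å MS, ClCH2CH2Cl (0.02 M), 0 °C to rt
Reagents that add atoms: none
Why: The cationic gold species formed from AuCl3 and AgOTf binds the oxirane oxygen, a ring A carbon next to O1 attacks the CH2 terminus from the rear, and proton loss from the arenium ion followed by protonation of the metal alkoxide gives the 3-chromanol, so the step is a pure isomerisation. The closest known reaction type is the Lewis acid promoted cycloalkylation of aryl glycidyl ethers to 3-chromanols, an intramolecular Friedel–Crafts alkylation paid for by oxirane strain. Ring C closes in the 6-endo-tet mode (both oxirane carbons end up in the new ring) with formation of C4–C4a. No stereocentre is created: only the C4–O bond breaks, so C3 stays S and its oxygen becomes the free 3-hydroxyl, while C2 is a spectator. The step needs 6-endo over 5-exo closure, which the unsubstituted and unhindered C4 secures, and site selectivity on ring A, which is no issue because the two carbons flanking O1 are related by symmetry and each is activated by all three oxygens. It also needs the benzylic C2–O1 bond and the allyl ether to survive, which a non-ionising solvent, a low catalyst loading, the 4'-benzyloxy group twisted out of conjugation by its two neighbours and the far higher reactivity of the strained oxirane should ensure.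

Step 10
Reactants: 14 (2R,3S)-2-[3-(allyloxy)-4,5-bis(benzyloxy)phenyl]-5,7-bis(benzyloxy)chroman-3-ol
Product: 15 (2R,3S)-2-[3-(allyloxy)-4,5-bis(benzyloxy)phenyl]-3,5,7-tris(benzyloxy)chroman
Conditions: NaH, BnBr, Bu4NI (cat.), DMF, 0 °C to rt
Reagents that add atoms: benzyl bromide, BrCc1ccccc1
Why: Williamson benzylation of the secondary alkoxide caps O3 so that the later acylation has only O3' to go to, and with all phenols masked no quinone methide pathway exists that could epimerise C2.

Step 11
Reactants: 15 (2R,3S)-2-[3-(allyloxy)-4,5-bis(benzyloxy)phenyl]-3,5,7-tris(benzyloxy)chroman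
Product: 16 2,3-bis(benzyloxy)-5-[(2R,3S)-3,5,7-tris(benzyloxy)chroman-2-yl]phenol
Conditions: Pd(PPh3)4 (5 mol%), morpholine (10 equiv), THF, rt
Reagents that add atoms: none
Why: Tsuji–Trost deallylation: zerovalent palladium ionises the aryl allyl ether to an allylpalladium cation and the phenoxide, morpholine captures the allyl unit, and benzyl ethers do not ionise under these conditions.

Step 12
Reactants: 16 2,3-bis(benzyloxy)-5-[(2R,3S)-3,5,7-tris(benzyloxy)chroman-2-yl]phenol; 17 3,4,5-tris(benzyloxy)benzoic acid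
Product: 18 2,3-bis(benzyloxy)-5-[(2R,3S)-3,5,7-tris(benzyloxy)chroman-2-yl]phenyl 3,4,5-tris(benzyloxy)benzoate
Conditions: DCC (1.5 equiv), DMAP (0.2 equiv), CH2Cl2, 0 °C to rt
Reagents that add atoms: none
Why: Steglich esterification at the only free hydroxyl of 16, with DMAP carrying the acyl group from the O-acylisourea to the hindered phenol.

Step 13
Reactants: 18 2,3-bis(benzyloxy)-5-[(2R,3S)-3,5,7-tris(benzyloxy)chroman-2-yl]phenyl 3,4,5-tris(benzyloxy)benzoate
Product: 19 gallocatechin 3'-O-gallate, (2R,3S)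
Conditions: H2 (1 atm), Pd(OH)2/C, THF–EtOAc, rt
Reagents that add atoms: none
Why: Hydrogenolysis of all eight benzyl ethers in one operation, the usual end of catechin gallate syntheses, run in a neutral non-nucleophilic solvent so that the aryl ester is neither solvolysed nor moved to O4', and mild enough for the cyclic benzylic C2–O1 bond and both stereocentres to persist.

**Compound list**
1 | methyl gallate | COC(=O)c1cc(O)c(O)c(O)c1 | starting material
2 | methyl 3,4-bis(benzyloxy)-5-hydroxybenzoate | COC(=O)c1cc(O)c(OCc2ccccc2)c(OCc2ccccc2)c1 | intermediate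
3 | methyl 3-(allyloxy)-4,5-bis(benzyloxy)benzoate | COC(=O)c1cc(OCC=C)c(OCc2ccccc2)c(OCc2ccccc2)c1 | intermediate
4 | [3-(allyloxy)-4,5-bis(benzyloxy)phenyl]methanol | OCc1cc(OCC=C)c(OCc2ccccc2)c(OCc2ccccc2)c1 | intermediate
5 | ethyl (triphenylphosphoranylidene)acetate | CCOC(=O)C=P(c1ccccc1)(c1ccccc1)c1ccccc1 | starting material
6 | 3-(allyloxy)-4,5-bis(benzyloxy)benzaldehyde (not isolated) | O=Cc1cc(OCC=C)c(OCc2ccccc2)c(OCc2ccccc2)c1 | intermediate
7 | ethyl (E)-3-[3-(allyloxy)-4,5-bis(benzyloxy)phenyl]prop-2-enoate | CCOC(=O)/C=C/c1cc(OCC=C)c(OCc2ccccc2)c(OCc2ccccc2)c1 | intermediate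
8 | (E)-3-[3-(allyloxy)-4,5-bis(benzyloxy)phenyl]prop-2-en-1-ol | OC/C=C/c1cc(OCC=C)c(OCc2ccccc2)c(OCc2ccccc2)c1 | intermediate
9 | {(2S,3S)-3-[3-(allyloxy)-4,5-bis(benzyloxy)phenyl]oxiran-2-yl}methanol | C=CCOc1cc([C@H]2[C@@H](O2)CO)cc(OCc2ccccc2)c1OCc1ccccc1 | intermediate
10 | 3,5-bis(benzyloxy)phenol | Oc1cc(OCc2ccccc2)cc(OCc2ccccc2)c1 | starting material
11 | (2S,3R)-3-[3-(allyloxy)-4,5-bis(benzyloxy)phenyl]-3-[3,5-bis(benzyloxy)phenoxy]propane-1,2-diol | C=CCOc1cc([C@@H](Oc2cc(OCc3ccccc3)cc(OCc3ccccc3)c2)[C@@H](O)CO)cc(OCc2ccccc2)c1OCc1ccccc1 | intermediate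
12 | (2S,3R)-3-[3-(allyloxy)-4,5-bis(benzyloxy)phenyl]-3-[3,5-bis(benzyloxy)phenoxy]-2-hydroxypropyl 4-toluenesulfonate (not isolated) | C=CCOc1cc([C@@H](Oc2cc(OCc3ccccc3)cc(OCc3ccccc3)c2)[C@@H](O)COS(=O)(=O)c2ccc(C)cc2)cc(OCc2ccccc2)c1OCc1ccccc1 | intermediate
13 | (2S)-2-{(R)-[3-(allyloxy)-4,5-bis(benzyloxy)phenyl][3,5-bis(benzyloxy)phenoxy]methyl}oxirane | C=CCOc1cc([C@@H](Oc2cc(OCc3ccccc3)cc(OCc3ccccc3)c2)[C@@H]2CO2)cc(OCc2ccccc2)c1OCc1ccccc1 | intermediate
14 | (2R,3S)-2-[3-(allyloxy)-4,5-bis(benzyloxy)phenyl]-5,7-bis(benzyloxy)chroman-3-ol | C=CCOc1cc([C@H]2Oc3cc(OCc4ccccc4)cc(OCc4ccccc4)c3C[C@@H]2O)cc(OCc2ccccc2)c1OCc1ccccc1 | intermediate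
15 | (2R,3S)-2-[3-(allyloxy)-4,5-bis(benzyloxy)phenyl]-3,5,7-tris(benzyloxy)chroman | C=CCOc1cc([C@H]2Oc3cc(OCc4ccccc4)cc(OCc4ccccc4)c3C[C@@H]2OCc2ccccc2)cc(OCc2ccccc2)c1OCc1ccccc1 | intermediate
16 | 2,3-bis(benzyloxy)-5-[(2R,3S)-3,5,7-tris(benzyloxy)chroman-2-yl]phenol | Oc1cc([C@H]2Oc3cc(OCc4ccccc4)cc(OCc4ccccc4)c3C[C@@H]2OCc2ccccc2)cc(OCc2ccccc2)c1OCc1ccccc1 | intermediate
17 | 3,4,5-tris(benzyloxy)benzoic acid | OC(=O)c1cc(OCc2ccccc2)c(OCc2ccccc2)c(OCc2ccccc2)c1 | starting material
18 | 2,3-bis(benzyloxy)-5-[(2R,3S)-3,5,7-tris(benzyloxy)chroman-2-yl]phenyl 3,4,5-tris(benzyloxy)benzoate | O=C(Oc1cc([C@H]2Oc3cc(OCc4ccccc4)cc(OCc4ccccc4)c3C[C@@H]2OCc2ccccc2)cc(OCc2ccccc2)c1OCc1ccccc1)c1cc(OCc2ccccc2)c(OCc2ccccc2)c(OCc2ccccc2)c1 | intermediate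
19 | gallocatechin 3'-O-gallate, (2R,3S) | O=C(Oc1cc([C@H]2Oc3cc(O)cc(O)c3C[C@@H]2O)cc(O)c1O)c1cc(O)c(O)c(O)c1 | target

**Step count**
Total steps: 13. Longest linear sequence: 13 steps (1 to 19). Compounds 5, 10 and 17 enter as purchased.

**Steps most likely to fail**

Step 9. The catalyst may ionise the benzylic C2–O1 bond, which would expel the ring A phenol or scramble C2. Ring closure may also take the 5-exo course, the oxirane may isomerise by hydride shift, or the allyl ether may be attacked.
The fallback makes the same C4–C4a bond with reversed polarity. It sets out from 9 and 10 and comes back at 14. Phenol 10 is iodinated next to its hydroxyl (NIS, CH2Cl2, 0 °C) to 3,5-bis(benzyloxy)-2-iodophenol F1, which opens 9 under the conditions of step 7 to the iodo diol F2. PPh3 and CBr4 (Appel reaction) exchange only the primary hydroxyl and give the bromohydrin F3, and Et3SiOTf with 2,6-lutidine gives its triethylsilyl ether F4. n-BuLi in THF at −78 °C effects iodine–lithium exchange to the aryllithium F5. This displaces the primary bromide in a 6-exo-tet Parham-type cyclialkylation to the 3-O-triethylsilyl flavan F6, and Bu4NF then returns 14.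

Step 7. Payne rearrangement followed by attack at the terminal carbon, carbon alkylation by the ambident phloroglucinol-type phenoxide, or partial SN1 character at the electron-rich benzylic carbon would cost regiochemistry or the C2 configuration.
The fallback forms O1–C2 by Mitsunobu inversion on a non-benzylic epoxide. It sets out from 6 (isolated by running the MnO2 oxidation of 4 without the ylide) and comes back at 13. CH2=CHMgBr adds to 6 to give the racemic allylic alcohol F7. Sharpless kinetic resolution (Ti(OiPr)4, D-(−)-DIPT, TBHP 0.45 equiv, 4 Å MS, CH2Cl2, −20 °C) epoxidises the S enantiomer to the erythro epoxy alcohol F8 and leaves the R allylic alcohol F9 behind. A Mitsunobu reaction with 4-nitrobenzoic acid (PPh3, DIAD, toluene, 0 °C) inverts the carbinol centre to the 4-nitrobenzoate F10, and brief K2CO3/MeOH at 0 °C frees the threo epoxy alcohol F11. A second Mitsunobu reaction with 10 inverts the centre again and gives 13.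

Step 6. The electron-rich benzylic epoxide may be opened by the titanium Lewis acid or by isopropoxide during reaction and work-up, and the enantiomeric purity may suffer.
The fallback uses a reagent-controlled dioxirane epoxidation without any Lewis acid. It sets out from 8 and comes back at 9. It is a Shi epoxidation of 8 with the L-fructose-derived ketone (the enantiomer of the usual D-fructose-derived catalyst, which would give the 2R,3R series). The oxidant is KHSO5 (as 2KHSO5·KHSO4·K2SO4) in K2CO3 buffer at about pH 10, in MeCN–dimethoxymethane–water at 0 °C. The basic medium protects the acid-labile product, and the conjugated trans alkene should react well ahead of the monosubstituted allyl ether alkene.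

**Further compounds**
F1 | step 9 | 3,5-bis(benzyloxy)-2-iodophenol | Oc1cc(OCc2ccccc2)cc(OCc2ccccc2)c1I
F2 | step 9 | (2S,3R)-3-[3-(allyloxy)-4,5-bis(benzyloxy)phenyl]-3-[3,5-bis(benzyloxy)-2-iodophenoxy]propane-1,2-diol | C=CCOc1cc([C@@H](Oc2cc(OCc3ccccc3)cc(OCc3ccccc3)c2I)[C@@H](O)CO)cc(OCc2ccccc2)c1OCc1ccccc1
F3 | step 9 | (2R,3R)-3-[3-(allyloxy)-4,5-bis(benzyloxy)phenyl]-3-[3,5-bis(benzyloxy)-2-iodophenoxy]-1-bromopropan-2-ol | C=CCOc1cc([C@@H](Oc2cc(OCc3ccccc3)cc(OCc3ccccc3)c2I)[C@@H](O)CBr)cc(OCc2ccccc2)c1OCc1ccccc1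
F4 | step 9 | triethylsilyl ether of F3 | C=CCOc1cc([C@@H](Oc2cc(OCc3ccccc3)cc(OCc3ccccc3)c2I)[C@@H](O[Si](CC)(CC)CC)CBr)cc(OCc2ccccc2)c1OCc1ccccc1
F5 | step 9 | aryllithium from F4 (lithium in place of iodine, not isolated) | C=CCOc1cc([C@@H](Oc2cc(OCc3ccccc3)cc(OCc3ccccc3)c2[Li])[C@@H](O[Si](CC)(CC)CC)CBr)cc(OCc2ccccc2)c1OCc1ccccc1
F6 | step 9 | (2R,3S)-2-[3-(allyloxy)-4,5-bis(benzyloxy)phenyl]-5,7-bis(benzyloxy)-3-(triethylsilyloxy)chroman | C=CCOc1cc([C@H]2Oc3cc(OCc4ccccc4)cc(OCc4ccccc4)c3C[C@@H]2O[Si](CC)(CC)CC)cc(OCc2ccccc2)c1OCc1ccccc1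
F7 | step 7 | racemic 1-[3-(allyloxy)-4,5-bis(benzyloxy)phenyl]prop-2-en-1-ol | C=CCOc1cc(C(O)C=C)cc(OCc2ccccc2)c1OCc1ccccc1
F8 | step 7 | (R)-[3-(allyloxy)-4,5-bis(benzyloxy)phenyl][(2S)-oxiran-2-yl]methanol (erythro) | C=CCOc1cc([C@@H](O)[C@@H]2CO2)cc(OCc2ccccc2)c1OCc1ccccc1
F9 | step 7 | (R)-1-[3-(allyloxy)-4,5-bis(benzyloxy)phenyl]prop-2-en-1-ol (unreacted enantiomer) | C=CCOc1cc([C@H](O)C=C)cc(OCc2ccccc2)c1OCc1ccccc1
F10 | step 7 | (S)-[3-(allyloxy)-4,5-bis(benzyloxy)phenyl][(2S)-oxiran-2-yl]methyl 4-nitrobenzoate | C=CCOc1cc([C@H](OC(=O)c2ccc(cc2)[N+](=O)[O-])[C@@H]2CO2)cc(OCc2ccccc2)c1OCc1ccccc1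
F11 | step 7 | (S)-[3-(allyloxy)-4,5-bis(benzyloxy)phenyl][(2S)-oxiran-2-yl]methanol (threo) | C=CCOc1cc([C@H](O)[C@@H]2CO2)cc(OCc2ccccc2)c1OCc1ccccc1
F0 | step 6 | none | none
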